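**Plan**

- Feature used: ring C (C1, C9a, C9, C10, C11, C12) carries the C10 ethyl, the C11 oxygen, the C13 branch on C12 and the C8 branch on C9 on one face, next to the oxidized pair C9a/C1. This is the footprint of a bicyclo[2.2.2]octenone whose etheno bridge is C8=C13, with C13 already bearing methyl C15.
- Cuts: N4–C5 and N4=C9a (azepine, pyrroline), C3–C18 (lactone D arm), the C14 carbonyl (CO), C7=C8, C1–C2; reconnection of C8 to C13; then C9–C10 and C11–C12 by a [4+2] between a masked o-benzoquinone and a (Z)-butenyl ether.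
- Forward order: ring C by the Diels–Alder reaction, vinyl addition at C1, ozonolytic opening of the bridge, Wittig chain at C8, carbonylative closure of the C11/C12 lactone, Mannich attachment of the butenolide (ring D), then pyrroline and azepine closure.
- Stereochemistry: (Z)-ether geometry and endo addition give C10/C11/C12; the 1-arylethyl group on oxygen gives the absolute sense; the bicyclic template gives C1; convex-face hydrogenations give C13 and C20; the tert-butanesulfinyl group gives C3; the threo-selective vinylogous Mannich reaction gives C18.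

Key step: step 3

Assumption: facial induction by the 1-arylethyl group is taken to follow the usual model for (Z)-alkenyl ethers (s-trans C–O conformer, carbinol C–H in the enol ether plane, diene approaching anti to the aryl ring), which calls for the (R)-alcohol; the 4-methoxy group is added so that the auxiliary can later be removed with DDQ.

Locants are those of the alkaloid skeleton: N4; ring C = C1, C9a, C9, C10, C11, C12; C13–C15 = lactone on C11/C12 (C14 carbonyl, C15 methyl); C16–C17 = ethyl; C18–C22 = lactone D.

**Route**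

Step 1
Reactants: 1 (R)-1-(4-methoxyphenyl)ethanol; 2 (E)-1-bromobut-2-ene (crotyl bromide)
Product: 3 (R)-1-(4-methoxyphenyl)ethyl (E)-but-2-enyl ether
Conditions: NaH, Bu4NI (cat.), THF/DMF, 0 °C to rt
Reagents that add atoms: none
Why: Williamson etherification of the sodium alkoxide at the primary allylic bromide, which does not touch the carbinol stereocentre.

Step 2
Reactants: 3 (R)-1-(4-methoxyphenyl)ethyl (E)-but-2-enyl ether
Product: 4 (Z)-but-1-enyl (R)-1-(4-methoxyphenyl)ethyl ether
Conditions: KOtBu (0.3 equiv), DMSO, 60 °C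
Reagents that add atoms: none
Why: Base-mediated prototropic isomerization of an allylic ether, in which deprotonation through a potassium-bridged cisoid allyl anion should deliver the (Z)-enol ether.

Step 3
Reactants: 5 2-methoxy-5-methylphenol; 4 (Z)-but-1-enyl (R)-1-(4-methoxyphenyl)ethyl ether (3 equiv)
Product: 7 endo bicyclo[2.2.2]octenone adduct, via masked o-benzoquinone 6 (not isolated)
Conditions: PhI(OAc)2 (1.1 equiv), MeOH, 0 °C to rt, slow addition of 5 to the oxidant and 4; excess 4 should be recoverable
Reagents that add atoms: methanol CO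
Why: Trivalent-iodine oxidation of 5 in methanol gives the electron-poor dienone 6, whose diene carbons (C12, C13, C8, C9 of the alkaloid) combine with the electron-rich ether 4 in a concerted but asynchronous inverse-electron-demand Diels–Alder reaction, the known behaviour of masked o-benzoquinones toward enol ethers, 1,2-disubstituted ones included. Ring C is closed by this intermolecular [4+2] cycloaddition, which forms C9–C10 and C11–C12 and leaves C1 as ketone, C9a as ketal and C8=C13 as the etheno bridge. Regiochemistry follows the polarization of both partners: the nucleophilic β-carbon of the enol ether (C10) bonds to the δ-carbon of the dienone (C9) and the oxygen-bearing carbon (C11) to the α-carbon (C12). The (Z) geometry of 4 is transferred suprafacially so that ethyl and oxygen are cis, and the endo orientation of the alkoxy group places both syn to the new bridge, which also fixes the bridgeheads C9 and C12 relative to them. The absolute sense is set by the (R)-1-arylethyl group, whose aryl ring shields the Re face of C11 in the s-trans conformer so that the diene adds to the Si face, and the minor facial diastereomer should be removable by chromatography. Competing self-dimerization of 6 is held back by keeping its concentration low through slow addition of 5 in the presence of excess 4.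

Step 4
Reactants: 7 endo bicyclo[2.2.2]octenone adduct
Product: 8 C1 vinyl carbinol (vinyl syn to the etheno bridge)
Conditions: CH2=CHMgBr, THF, −78 to 0 °C
Reagents that add atoms: vinylmagnesium bromide C=C[Mg]Br
Why: Grignard 1,2-addition to the bridge ketone, expected from the face flanked by the sp2 carbons of the C8=C13 bridge and not from the face blocked by H10 and H11 of the saturated bridge, which sets C1 with its carbon substituent cis to C13.

Step 5
Reactants: 8 C1 vinyl carbinol
Product: 10 C1,C3 diol, via B-alkyl-9-borabicyclo[3.3.1]nonane 9 (not isolated)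
Conditions: 9-BBN, THF, 0 °C to rt; then NaOH, H2O2, 0 °C
Reagents that add atoms: hydrogen peroxide OO
Why: Anti-Markovnikov hydroboration–oxidation, in which the bulky borane should take the monosubstituted vinyl group and leave the trisubstituted, doubly flanked bridge alkene.

Step 6
Reactants: 10 C1,C3 diol
Product: 11 bis(triethylsilyl) ether
Conditions: Et3SiOTf, 2,6-lutidine, CH2Cl2, −78 to 0 °C
Reagents that add atoms: triethylsilyl trifluoromethanesulfonate CC[Si](CC)(CC)OS(=O)(=O)C(F)(F)F
Why: Silylation of the primary and the tertiary hydroxyl with a silyl triflate under buffered conditions, which the ketone-derived ketal (no enolizable position toward the bridgehead) and the benzylic ether should tolerate.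

Step 7
Reactants: 11 bis(triethylsilyl) ether
Product: 13 ring C keto aldehyde (C9 formyl and C12 acetyl), via secondary ozonide 12 (not isolated)
Conditions: O3, CH2Cl2, −78 °C, Sudan Red 7B as end-point indicator; then PPh3, −78 °C to rt
Reagents that add atoms: ozone [O-][O+]=O
Why: Ozonolysis with reductive work-up of the only alkene, which opens the bicycle to ring C with an aldehyde at C8 and a methyl ketone at C13 that are chemically distinct and cis on the ring, without touching a stereocentre.

Step 8
Reactants: 13 ring C keto aldehyde; 14 [3-(benzyloxy)propyl]triphenylphosphonium bromide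
Product: 15 (Z)-C7=C8 alkene methyl ketone
Conditions: 14, KN(SiMe3)2, THF, −78 °C; then 13, −78 to 0 °C
Reagents that add atoms: none
Why: Wittig olefination with an unstabilized ylide, which should add to the aldehyde at a temperature at which the hindered methyl ketone is neither attacked nor enolized; the alkene geometry is irrelevant because the bond is reduced later.

Step 9
Reactants: 15 (Z)-C7=C8 alkene methyl ketone
Product: 16 C13 enol triflate
Conditions: KN(SiMe3)2, THF, −78 °C; then PhNTf2, −78 to 0 °C
Reagents that add atoms: N-phenylbis(trifluoromethanesulfonimide) O=S(=O)(N(c1ccccc1)S(=O)(=O)C(F)(F)F)C(F)(F)F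
Why: Kinetic enolization and O-triflation, in which the amide base should remove a methyl (C15) proton in preference to the hindered tertiary H12, so that C12 is not epimerized and the C11 ether is not eliminated.

Step 10
Reactants: 16 C13 enol triflate
Product: 17 C11 alcohol
Conditions: DDQ, CH2Cl2/pH 7 buffer, 0 °C
Reagents that add atoms: none
Why: Oxidative cleavage of the electron-rich 4-methoxybenzylic ether by hydride abstraction and hydrolysis, which should leave the plain benzyl ether, the silyl ethers and the enol triflate in place.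

Step 11
Reactants: 17 C11 alcohol
Product: 18 cis-fused α-methylene lactone
Conditions: Pd(PPh3)4 (10 mol %), CO (1 atm), Et3N, DMF, 60 °C
Reagents that add atoms: carbon monoxide [C-]#[O+]
Why: Carbonylative lactonization of a hydroxy vinyl triflate (oxidative addition to zerovalent palladium, CO insertion, capture of the acylpalladium by the cis C11 hydroxyl), which installs C14 and should outpace Heck-type insertion into the remote alkene under CO.

Step 12
Reactants: 18 cis-fused α-methylene lactone
Product: 19 saturated α-methyl lactone C5 alcohol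
Conditions: H2 (1 atm), Pd/C, EtOAc, rt
Reagents that add atoms: none
Why: Heterogeneous hydrogenation that saturates C7=C8 and the exocyclic C13=C15 alkene and hydrogenolyses the benzyl ether in one operation, with hydrogen delivered to the open convex face of the lactone (the face of H11 and H12) so that methyl C15 ends on the concave face as C13 requires.

Step 13
Reactants: 19 saturated α-methyl lactone C5 alcohol
Product: 20 C5 chloride
Conditions: PPh3, N-chlorosuccinimide, CH2Cl2, 0 °C to rt
Reagents that add atoms: N-chlorosuccinimide O=C1CCC(=O)N1Cl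
Why: Appel-type chlorination of the only free (primary) alcohol under neutral conditions, giving a leaving group that should survive all later steps.

Step 14
Reactants: 20 C5 chloride
Product: 21 C3 aldehyde
Conditions: (COCl)2, DMSO, CH2Cl2, −78 to −40 °C; then Et3N, −78 °C to rt
Reagents that add atoms: none
Why: Swern oxidation applied directly to the primary triethylsilyl ether, which is cleaved and oxidized by the chlorosulfonium reagent while the tertiary silyl ether at C1 stays, giving the β-silyloxy aldehyde in one operation.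

Step 15
Reactants: 21 C3 aldehyde; 22 (R)-tert-butanesulfinamide
Product: 23 (R,E)-N-sulfinyl aldimine
Conditions: Ti(OEt)4, THF, rt
Reagents that add atoms: none
Why: Lewis acid-mediated condensation of an aldehyde with a sulfinamide, in which Ti(OEt)4 also scavenges water and the protected β-oxygen prevents elimination.

Step 16
Reactants: 24 3-methylfuran-2(5H)-one
Product: 25 2-(tert-butyldimethylsilyloxy)-3-methylfuran
Conditions: tBuMe2SiOTf, Et3N, CH2Cl2, 0 °C
Reagents that add atoms: tert-butyldimethylsilyl trifluoromethanesulfonate CC(C)(C)[Si](C)(C)OS(=O)(=O)C(F)(F)F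
Why: Soft enolization and O-silylation of the butenolide, which gives the aromatic 2-silyloxyfuran.

Step 17
Reactants: 23 (R,E)-N-sulfinyl aldimine; 25 2-(tert-butyldimethylsilyloxy)-3-methylfuran
Product: 26 (3S,18S)-butenolide sulfinamide
Conditions: Me3SiOTf (0.5 equiv), CH2Cl2, −78 °C
Reagents that add atoms: none
Why: Lewis acid-promoted vinylogous Mannich reaction of the Mukaiyama type, in which furan C5 should add through an open transition state to the imine face anti to the tert-butyl group of the s-cis (R)-sulfinyl imine (the Re face) to give C3 (S), while the usual threo preference of 2-silyloxyfurans toward activated C=N bonds gives C18 (S).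

Step 18
Reactants: 26 (3S,18S)-butenolide sulfinamide
Product: 27 (3S,18S,20S)-lactone D sulfinamide
Conditions: H2 (1 atm), Pd/C, EtOAc, rt
Reagents that add atoms: none
Why: Catalytic hydrogenation of the butenolide from the face opposite its C18 substituent, which gives the 18,20-cis lactone (C20 S) and should spare the alkyl chloride and the sulfinamide at atmospheric pressure.

Step 19
Reactants: 27 (3S,18S,20S)-lactone D sulfinamide
Product: 29 1-pyrroline (N4=C9a), via amino ketone hydrochloride 28 (not isolated)
Conditions: 2 M HCl, THF, rt to 40 °C; then NaHCO3 (aq.), 0 °C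
Reagents that add atoms: none
Why: Acidic solvolysis that cleaves the N–S bond and the tertiary silyl ether and hydrolyses the ketal, after which the γ-amino ketone, protonated until it condenses, should close the five-membered imine with the C9a ketone faster than a free amine could attack lactone D.

Step 20
Reactants: 29 1-pyrroline (N4=C9a)
Product: 31 target alkaloid CNP0179500.1, via bicyclic iminium chloride 30 (not isolated)
Conditions: NaI (0.2 equiv), iPr2NEt, MeCN (0.005 M), 70 °C
Reagents that add atoms: none
Why: Intramolecular N-alkylation of the cyclic imine (7-exo-tet, iodide catalysis by Finkelstein exchange, high dilution) to iminium 30, which can lose a proton only from C9 because C1 is quaternary and therefore gives the C9=C9a enamine of the target.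

**Compound list**

1 | (R)-1-(4-methoxyphenyl)ethanol | C[C@@H](O)c1ccc(OC)cc1 | starting material
2 | (E)-1-bromobut-2-ene (crotyl bromide) | C/C=C/CBr | starting material
3 | (R)-1-(4-methoxyphenyl)ethyl (E)-but-2-enyl ether | C/C=C/CO[C@H](C)c1ccc(OC)cc1 | intermediate
4 | (Z)-but-1-enyl (R)-1-(4-methoxyphenyl)ethyl ether | CC/C=C\O[C@H](C)c1ccc(OC)cc1 | intermediate
5 | 2-methoxy-5-methylphenol | COc1ccc(C)cc1O | starting material
6 | 6,6-dimethoxy-3-methylcyclohexa-2,4-dien-1-one (masked o-benzoquinone, not isolated) | COC1(OC)C=CC(C)=CC1=O | intermediate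
7 | 8-ethyl-3,3-dimethoxy-7-[(R)-1-(4-methoxyphenyl)ethoxy]-6-methylbicyclo[2.2.2]oct-5-en-2-one; ethyl and aryl-ethoxy cis, both syn to the C5=C6 bridge | CC[C@@H]1[C@H]2C(OC)(OC)C(=O)[C@H](C(C)=C2)[C@@H]1O[C@H](C)c3ccc(OC)cc3 | intermediate
8 | 2-vinyl carbinol of 7 (vinyl syn to the C5=C6 bridge, hydroxyl toward the saturated bridge) | CC[C@@H]1[C@H]2C(OC)(OC)[C@](O)(C=C)[C@H](C(C)=C2)[C@@H]1O[C@H](C)c3ccc(OC)cc3 | intermediate
9 | B-alkyl-9-borabicyclo[3.3.1]nonane from 8 (boron on the terminal carbon, not isolated) | CC[C@@H]1[C@H]2C(OC)(OC)[C@](O)(CCB3C4CCCC3CCC4)[C@H](C(C)=C2)[C@@H]1O[C@H](C)c5ccc(OC)cc5 | intermediate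
10 | 2-(2-hydroxyethyl) carbinol (C1,C3 diol) | CC[C@@H]1[C@H]2C(OC)(OC)[C@](O)(CCO)[C@H](C(C)=C2)[C@@H]1O[C@H](C)c3ccc(OC)cc3 | intermediate
11 | bis(triethylsilyl) ether of 10 | CC[C@@H]1[C@H]2C(OC)(OC)[C@](O[Si](CC)(CC)CC)(CCO[Si](CC)(CC)CC)[C@H](C(C)=C2)[C@@H]1O[C@H](C)c3ccc(OC)cc3 | intermediate
12 | secondary ozonide (1,2,4-trioxolane across C8 and C13) of 11 (not isolated) | CC[C@@H]1[C@H]2C(OC)(OC)[C@](O[Si](CC)(CC)CC)(CCO[Si](CC)(CC)CC)[C@H](C3(C)OC2OO3)[C@@H]1O[C@H](C)c4ccc(OC)cc4 | intermediate
13 | ring C keto aldehyde: C9 formyl and C12 acetyl cis; C9a dimethyl ketal; C1 OSiEt3 and CH2CH2OSiEt3; C10 ethyl; C11 aryl-ethoxy | CC[C@@H]1[C@H](C=O)C(OC)(OC)[C@](O[Si](CC)(CC)CC)(CCO[Si](CC)(CC)CC)[C@H](C(C)=O)[C@@H]1O[C@H](C)c2ccc(OC)cc2 | intermediate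
14 | [3-(benzyloxy)propyl]triphenylphosphonium bromide | [Br-].C(CCOCc1ccccc1)[P+](c1ccccc1)(c1ccccc1)c1ccccc1 | starting material
15 | (Z)-C7=C8 alkene with C5 benzyl ether; C12 acetyl | CC[C@@H]1[C@H](/C=C\CCOCc2ccccc2)C(OC)(OC)[C@](O[Si](CC)(CC)CC)(CCO[Si](CC)(CC)CC)[C@H](C(C)=O)[C@@H]1O[C@H](C)c3ccc(OC)cc3 | intermediate
16 | C13 enol triflate (1-(triflyloxy)vinyl on C12) | CC[C@@H]1[C@H](/C=C\CCOCc2ccccc2)C(OC)(OC)[C@](O[Si](CC)(CC)CC)(CCO[Si](CC)(CC)CC)[C@H](C(=C)OS(=O)(=O)C(F)(F)F)[C@@H]1O[C@H](C)c3ccc(OC)cc3 | intermediate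
17 | C11 alcohol with C13 enol triflate | CC[C@@H]1[C@H](/C=C\CCOCc2ccccc2)C(OC)(OC)[C@](O[Si](CC)(CC)CC)(CCO[Si](CC)(CC)CC)[C@H](C(=C)OS(=O)(=O)C(F)(F)F)[C@@H]1O | intermediate
18 | cis-fused α-methylene-γ-butyrolactone on C11/C12 | CC[C@@H]1[C@H](/C=C\CCOCc2ccccc2)C(OC)(OC)[C@](O[Si](CC)(CC)CC)(CCO[Si](CC)(CC)CC)[C@H]3[C@@H]1OC(=O)C3=C | intermediate
19 | saturated α-methyl lactone (C13 methyl on the concave face) with 4-hydroxybutyl chain on C9 | CC[C@@H]1[C@H](CCCCO)C(OC)(OC)[C@](O[Si](CC)(CC)CC)(CCO[Si](CC)(CC)CC)[C@H]2[C@@H]1OC(=O)[C@H]2C | intermediate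
20 | C5 chloride (4-chlorobutyl on C9) | CC[C@@H]1[C@H](CCCCCl)C(OC)(OC)[C@](O[Si](CC)(CC)CC)(CCO[Si](CC)(CC)CC)[C@H]2[C@@H]1OC(=O)[C@H]2C | intermediate
21 | C3 aldehyde (C1 bears OSiEt3 and CH2CHO) | CC[C@@H]1[C@H](CCCCCl)C(OC)(OC)[C@](O[Si](CC)(CC)CC)(CC=O)[C@H]2[C@@H]1OC(=O)[C@H]2C | intermediate
22 | (R)-tert-butanesulfinamide | CC(C)(C)[S@@](=O)N | starting material
23 | (R,E)-N-tert-butanesulfinyl aldimine of 21 | CC[C@@H]1[C@H](CCCCCl)C(OC)(OC)[C@](O[Si](CC)(CC)CC)(C/C=N/[S@](=O)C(C)(C)C)[C@H]2[C@@H]1OC(=O)[C@H]2C | intermediate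
24 | 3-methylfuran-2(5H)-one | CC1=CCOC1=O | starting material
25 | 2-(tert-butyldimethylsilyloxy)-3-methylfuran | Cc1ccoc1O[Si](C)(C)C(C)(C)C | intermediate
26 | (3S,18S)-butenolide sulfinamide (threo) | CC[C@@H]1[C@H](CCCCCl)C(OC)(OC)[C@](O[Si](CC)(CC)CC)(C[C@H](N[S@](=O)C(C)(C)C)[C@@H]3C=C(C)C(=O)O3)[C@H]2[C@@H]1OC(=O)[C@H]2C | intermediate
27 | (3S,18S,20S)-lactone D sulfinamide (18,20-cis) | CC[C@@H]1[C@H](CCCCCl)C(OC)(OC)[C@](O[Si](CC)(CC)CC)(C[C@H](N[S@](=O)C(C)(C)C)[C@@H]3C[C@H](C)C(=O)O3)[C@H]2[C@@H]1OC(=O)[C@H]2C | intermediate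
28 | amino ketone hydrochloride (C3 ammonium, C9a ketone, C1 hydroxyl; not isolated) | CC[C@@H]1[C@H](CCCCCl)C(=O)[C@](O)(C[C@H](N)[C@@H]2C[C@H](C)C(=O)O2)[C@H]3[C@@H]1OC(=O)[C@H]3C.Cl | intermediate
29 | 1-pyrroline (N4=C9a) with 4-chlorobutyl on C9 | CC[C@@H]1[C@H](CCCCCl)C3=N[C@H]([C@@H]2C[C@H](C)C(=O)O2)C[C@]3(O)[C@H]2[C@@H]1OC(=O)[C@H]2C | intermediate
30 | bicyclic iminium chloride (N4–C5 closed, N4=C9a; not isolated) | CC[C@@H]1[C@H]2C3=[N+](CCCC2)[C@H]([C@@H]2C[C@H](C)C(=O)O2)C[C@]3(O)[C@H]2[C@@H]1OC(=O)[C@H]2C.[Cl-] | intermediate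
31 | CNP0179500.1 | CC[C@@H]1C2=C3N(CCCC2)[C@H]([C@@H]2C[C@H](C)C(=O)O2)C[C@]3(O)[C@H]2[C@@H]1OC(=O)[C@H]2C | target

**Count and weak points**

Total: 20 steps, of which 19 are on the main line and one (step 16) prepares silyloxyfuran 25.
Longest linear sequence: 19 steps (steps 1–15 and 17–20).

Steps most likely to fail:

Step 3. Self-dimerization of dienone 6 may outrun the cross cycloaddition with the hindered 1,2-disubstituted enol ether, and facial discrimination by the auxiliary may be weak at room temperature. The fallback sets out from 5 and comes back at 7. Bromination para to the hydroxyl (N-bromosuccinimide, MeCN, 0 °C) gives 4-bromo-2-methoxy-5-methylphenol F1. Oxidation with PhI(OAc)2 in MeOH gives 4-bromo-6,6-dimethoxy-3-methylcyclohexa-2,4-dien-1-one F2, a masked o-benzoquinone blocked against dimerization and more electron-poor. It can therefore be combined with a slight excess of 4 at lower temperature over a longer time to give the 5-bromo adduct F3. Radical debromination (Bu3SnH, AIBN, toluene, 80 °C) then returns to 7.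

Step 17. The C3/C18 pair may be poorly controlled (wrong facial sense on the sulfinyl imine or a weak threo preference), and the silyl triflate may ionize the C9a ketal. The fallback sets out from 21, takes C20 from the chiral pool, relays it to C18 and C3, and comes back at 29.
- Wittig methylenation (Ph3P=CH2, THF, 0 °C) gives the C1-allyl compound F4.
- Cross-metathesis with commercial (S)-2-methylpent-4-enoic acid (second-generation Grubbs catalyst, CH2Cl2, 40 °C) gives the (E)-alkenoic acid F5.
- Iodolactonization (I2, NaHCO3, MeCN, 0 °C) closes lactone D by anti addition across the (E)-alkene and places iodine on C3, giving iodolactone F6. The 18,20-cis ring is the one expected to be favoured, and the trans isomer would be separated.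
- SN2 displacement with NaN3 (DMF, 50 °C) inverts C3 to the (3S)-azide F7, so that nitrogen and oxygen end threo as in the target.
- Aqueous HCl in THF removes the silyl ether and the ketal to give the azido ketone F8.
- PPh3 (THF, rt to 50 °C) then effects a Staudinger reaction and intramolecular aza-Wittig condensation with the C9a ketone and returns to pyrroline 29, without a free amine ever standing next to lactone D.

Step 12. Palladium may move the exocyclic double bond into the ring to the tetrasubstituted butenolide, which would erase C12 and C13 and resist reduction. The fallback sets out from 18 and comes back at 19. Conjugate reduction with LiBH(sec-Bu)3 (THF, −78 °C) and protonation of the lactone enolate on its convex face (NH4Cl, −78 °C) gives the α-methyl lactone F9, with the benzyl ether and the C7=C8 alkene still in place. Hydrogenation (H2, Pd/C, EtOAc) then saturates the alkene, removes the benzyl group and returns to 19.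

**Further compounds**

F1 | step 3 | 4-bromo-2-methoxy-5-methylphenol | COc1cc(Br)c(C)cc1O
F2 | step 3 | 4-bromo-6,6-dimethoxy-3-methylcyclohexa-2,4-dien-1-one | COC1(OC)C=C(Br)C(C)=CC1=O
F3 | step 3 | 5-bromo-8-ethyl-3,3-dimethoxy-7-[(R)-1-(4-methoxyphenyl)ethoxy]-6-methylbicyclo[2.2.2]oct-5-en-2-one | CC[C@@H]1[C@H]2C(OC)(OC)C(=O)[C@H](C(C)=C2Br)[C@@H]1O[C@H](C)c3ccc(OC)cc3
F4 | step 17 | C1-allyl compound (methylenation product of 21) | CC[C@@H]1[C@H](CCCCCl)C(OC)(OC)[C@](O[Si](CC)(CC)CC)(CC=C)[C@H]2[C@@H]1OC(=O)[C@H]2C
F5 | step 17 | (E)-C3=C18 alkenoic acid with (20S)-methyl | CC[C@@H]1[C@H](CCCCCl)C(OC)(OC)[C@](O[Si](CC)(CC)CC)(C/C=C/C[C@H](C)C(=O)O)[C@H]2[C@@H]1OC(=O)[C@H]2C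
F6 | step 17 | C3 iodide with lactone D closed (18S,20S) | CC[C@@H]1[C@H](CCCCCl)C(OC)(OC)[C@](O[Si](CC)(CC)CC)(C[C@@H](I)[C@@H]3C[C@H](C)C(=O)O3)[C@H]2[C@@H]1OC(=O)[C@H]2C
F7 | step 17 | (3S)-azide | CC[C@@H]1[C@H](CCCCCl)C(OC)(OC)[C@](O[Si](CC)(CC)CC)(C[C@H](N=[N+]=[N-])[C@@H]3C[C@H](C)C(=O)O3)[C@H]2[C@@H]1OC(=O)[C@H]2C
F8 | step 17 | (3S)-azido C9a ketone with free C1 hydroxyl | CC[C@@H]1[C@H](CCCCCl)C(=O)[C@](O)(C[C@H](N=[N+]=[N-])[C@@H]2C[C@H](C)C(=O)O2)[C@H]3[C@@H]1OC(=O)[C@H]3C
F9 | step 12 | α-methyl lactone with C7=C8 alkene and benzyl ether retained | CC[C@@H]1[C@H](/C=C\CCOCc2ccccc2)C(OC)(OC)[C@](O[Si](CC)(CC)CC)(CCO[Si](CC)(CC)CC)[C@H]3[C@@H]1OC(=O)[C@H]3C
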